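## Analysis of the target

Compound 29 is a 7-oxabicyclo[4.1.0]heptan-2-one: a cyclohexanone (ring A) fused to an epoxide, carrying a 3-methylbutanoate and a seven-carbon cross-conjugated dienone chain that ends in a tertiary allylic hydroperoxide. The ring is numbered like carvone: C1 (C=O), C2 (methyl, epoxide), C3 (epoxide CH), C4 (CH2), C5 (side chain), C6 (ester). The chain continues C7 (=CH2), C8 (C=O), C9=C10 (E), C11 (CMe2OOH). All four stereocentres (C2, C3, C5, C6) are S. In relative terms the C6 oxygen is trans to the C5 carbon substituent, the epoxide oxygen is cis to it, and the C2 methyl group lies on the opposite face. The hydroperoxide, the 1,1-disubstituted enone, the α-acyloxy ketone (acyl shift, epimerisable C6) and the α,β-epoxy ketone rule out strong nucleophiles, bases and reductants late in the synthesis, so the side chain must come last. The hard part is the epoxide face: C5 is separated from C3 by the C4 methylene, and no reagent-controlled epoxidation can be relied on to choose the face that carries the C5 substituent. The strategy rests on the 1,3-relationship of C5 and C3 and on the fact that the oxygen on C3 and the carbon on C5 share one face. If that carbon (the future C7) is a carboxyl group, it can reach C3 across the ring, deliver oxygen to that face, and afterwards be turned into the side chain.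

## Retrosynthetic reasoning

**29 ⇒ 28.** The hydroperoxide O–H is masked as a perketal until the end. The last step then only has to cleave an acetal under mild acid, which the epoxy ketone, ester and dienone should tolerate.

**28 ⇒ 23 + 27.** The C7–C8 and C8–C9 bonds are cut, so that C8 comes from a one-carbon carbonyl insertion between an enol triflate (23) and an alkenylstannane (27). This keeps the dienone and the peroxide out of all ring chemistry. The forward reaction must join three components without disturbing the epoxy ketone or the O–O bond. Stannane 27 goes back through alkyne 26 and hydroperoxide 25 to alcohol 24.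

**23 ⇒ 21 ⇒ 20 ⇒ 19 ⇒ 18.** The ester on C6 and the ketone on C1 are introduced only after all organometallic steps. C1 is oxidised first (19 → 20), so that the remaining silyl group is removed from an epoxy ketone, which resists acid better than a plain epoxide. The C6 hydroxyl is acylated last, so no free neighbouring hydroxyl is ever present that could take over the acyl group.

**18 ⇒ 17 ⇒ 16.** The C7=CH2 unit is traced to a methyl ketone and this to a Weinreb amide. C7 is thereby a carboxyl carbon, which is what the key step needs.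

**16 ⇒ 14 ⇒ 13 (key disconnection).** The epoxide is opened retrosynthetically to a trans-iodohydrin whose C3 oxygen is tied to the C5 carbonyl as a bridged lactone (14). Cutting the C3–O bond of 14 leads to the cyclohexene acid 13. The forward iodolactonisation puts oxygen on C3 from the C5 face and iodine on C2 from the other face. Opening the lactone then lets the C3 alkoxide displace iodide with inversion at C2.

**13 ⇒ 12 ⇒ 11 ⇒ 10 ⇒ 9 ⇒ 8.** The two ring oxygens come from enone 8: α′-hydroxylation trans to the C5 ester sets C6, and 1,2-reduction turns the carbonyl into a protected alcohol so that the alkene becomes electron-rich enough for the key step. Two different silyl groups allow C1 and C6 to be addressed separately later.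

**8 ⇒ 6.** The C1 carbonyl is introduced by allylic oxidation of the C1 methylene with the double bond staying at C2–C3. This matters: the enone formed by oxidation with allylic transposition has the same constitution as 8 but is its enantiomer, so a method passing through a symmetrical allyl intermediate would erode the enantiomeric purity.

**6 ⇒ 5 ⇒ 3 + 4, and 3 ⇒ 1 + 2.** The ring and the C5 stereocentre come from an auxiliary-controlled Diels–Alder reaction of isoprene 4 with acrylimide 3, made from oxazolidinone 1 and acid chloride 2. Cutting C4–C5 and C1–C6 uses the para preference of a 2-substituted diene to place the methyl group on C2.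

## Alternatives that were turned down

**Alternative 1:** The carbocycle is cut at C4–C5 and C1–C6, as in the chosen route, but the dienophile already carries the C6 oxygen as its final ester. Forward, isoprene 4 and 3-[(2E)-3-(3-methylbutanoyloxy)prop-2-enoyl]-1,3-oxazolidin-2-one A2 would combine under Cu(SbF6)2 with a chiral tert-butyl bis(oxazoline) ligand (divalent copper) to give 3-[(1R,6R)-4-methyl-6-(3-methylbutanoyloxy)cyclohex-3-ene-1-carbonyl]-1,3-oxazolidin-2-one A1.
- For it: the step is catalytic, sets C5 and C6 together (trans, from the E geometry) and brings in the ester at once. On step count for these two centres it is clearly stronger than steps 1–6 of the chosen route.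
- Against it: isoprene is a sluggish diene and a β-acyloxy acrylimide a deactivated dienophile, and the regiochemistry rests on the methyl group alone.
- Against it: C1 of A1 is still a methylene, and its oxidation next to an ester-bearing carbon is unattractive.
- Against it: the 3-methylbutanoate would not survive the methyl nucleophile and amide bases needed to turn the acyl carbon into C7, so it would have to be exchanged anyway.
- Against it: the epoxide face is left unsolved.
- The chosen strategy gives, in exchange for more steps, a C6 protecting group that tolerates the side-chain chemistry and a built-in control element for the epoxide.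

**Alternative 2:** The cut is at C7–C8 and C8–C9. Forward, enol triflate 23, carbon monoxide and stannane 27 would couple under Pd(PPh3)4 (zerovalent palladium) with LiCl to give (1S,3S,4S,6S)-4-{(4E)-6-[(2-methoxypropan-2-yl)peroxy]-6-methyl-3-oxohepta-1,4-dien-2-yl}-1-methyl-2-oxo-7-oxabicyclo[4.1.0]heptan-3-yl 3-methylbutanoate A3, which is identical with 28.
- For it: it is convergent, forms two bonds at once, brings the peroxide in masked and exposes the dienone only at the very end. For the side chain it is as strong as anything else considered, and the chosen route adopts it as step 21.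
- Against it as the central idea: it says nothing about the four ring stereocentres. The triflate must already contain them, so a separate answer to the epoxide face is needed in any case.
- The chosen strategy supplies that answer and keeps this coupling as its endgame.

**Alternative 3:** The ring is cut at C1–C2. Forward, the aldehyde carbon of (3R,5R)-6-oxo-3-(prop-1-en-2-yl)-5-[(triethylsilyl)oxy]heptanal A5 (derived from (R)-limonene A6 by C6 oxygenation and cleavage of the ring alkene) would add, as its Breslow intermediate under a chiral triazolium carbene, to the methyl ketone to give (2S,3R,5R)-2-hydroxy-2-methyl-5-(prop-1-en-2-yl)-3-[(triethylsilyl)oxy]cyclohexan-1-one A4.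
- For it: C5 and the C7/C8 carbons come from the chiral pool, so no auxiliary, no methyl ketone/enol triflate detour and no carbonyl insertion are needed. On these points it is stronger.
- For it: the C1 carbonyl is formed directly, without a reduction/oxidation shuttle, and the tertiary oxygen on C2 can become the epoxide oxygen by displacement at C3.
- Against it: an aldehyde–ketone benzoin between two enolisable aliphatic carbonyls competes with aldol closure and is reversible. The C2 configuration would depend on the match between catalyst and a substrate with two stereocentres.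
- Against it: selective cleavage of the ring alkene beside the isopropenyl group, C6 oxidation next to a tertiary ketol, and oxidation of the isopropenyl methyl group to C8 in the presence of the C1 ketone each add uncertainty after the key step.
- The chosen strategy is longer but fixes the epoxide face by geometry alone, and every step has a close precedent.

Key step: step 10

## Route

Assumption: compounds 1, 2, 4, 22 and 24 are taken as commercially available.

**Step 1**
Reactants: 1 (R)-4-benzyl-1,3-oxazolidin-2-one; 2 acryloyl chloride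
Product: 3 (R)-3-acryloyl-4-benzyl-1,3-oxazolidin-2-one
Conditions: MeMgBr, THF, 0 °C; then 2, −78 → 0 °C
Reagents that add atoms: none
Why: N-acylation of the metalated oxazolidinone; the bromomagnesium salt is chosen because it acylates cleanly at low temperature with an acid chloride that polymerises easily.

**Step 2**
Reactants: 3 (R)-3-acryloyl-4-benzyl-1,3-oxazolidin-2-one; 4 isoprene
Product: 5 (R)-4-benzyl-3-[(S)-4-methylcyclohex-3-ene-1-carbonyl]-1,3-oxazolidin-2-one
Conditions: Et2AlCl (1.4 equiv), 4 (excess), CH2Cl2, −100 → −78 °C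
Reagents that add atoms: none
Why: Lewis-acid-promoted asymmetric Diels–Alder reaction; Et2AlCl chelates both imide carbonyls and fixes the s-cis enoyl conformer, so the diene adds to the face away from the benzyl group, which for the (R)-auxiliary should give the (S) ring carbon (the future C5). The methyl group ends para to the acyl carbon, as usual for a 2-substituted diene.

**Step 3**
Reactants: 5 (R)-4-benzyl-3-[(S)-4-methylcyclohex-3-ene-1-carbonyl]-1,3-oxazolidin-2-one
Product: 6 methyl (S)-4-methylcyclohex-3-ene-1-carboxylate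
Conditions: MeMgBr, MeOH, CH2Cl2, 0 °C
Reagents that add atoms: methanol, CO
Why: Transesterification of the N-acyl oxazolidinone at the exocyclic carbonyl by bromomagnesium methoxide; the conditions are mild enough to leave the α-stereocentre untouched, and the auxiliary is recovered.

**Step 4**
Reactants: 6 methyl (S)-4-methylcyclohex-3-ene-1-carboxylate
Product: 8 methyl (R)-4-methyl-5-oxocyclohex-3-ene-1-carboxylate, via allylic alcohol 7 (not isolated)
Conditions: SeO2 (cat.), t-BuOOH, CH2Cl2, 0 °C → rt; crude, then DMP, CH2Cl2, rt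
Reagents that add atoms: selenium dioxide (oxygen carrier), O=[Se]=O; tert-butyl hydroperoxide (terminal oxidant), CC(C)(C)OO
Why: Riley-type allylic oxidation (ene reaction, then [2,3]-sigmatropic shift) puts oxygen on the ring methylene next to the more substituted alkene carbon and returns the double bond to C2–C3; Dess–Martin oxidation then converges the alcohol and any enone already present on 8. A free allyl radical is avoided because oxygenation at its other terminus would give the enantiomer of 8. The descriptor changes from S to R only because the ring branch priorities change.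

**Step 5**
Reactants: 8 methyl (R)-4-methyl-5-oxocyclohex-3-ene-1-carboxylate
Product: 9 methyl (1R,6S)-6-hydroxy-4-methyl-5-oxocyclohex-3-ene-1-carboxylate
Conditions: KN(SiMe3)2, THF, −78 °C; 2-(phenylsulfonyl)-3-phenyloxaziridine, −78 °C; AcOH
Reagents that add atoms: 2-(phenylsulfonyl)-3-phenyloxaziridine, O=S(=O)(c1ccccc1)N1OC1c1ccccc1
Why: α′-Hydroxylation of the kinetic cross-conjugated enolate with an N-sulfonyloxaziridine; the ketone α′-position is deprotonated faster than the ester α-position. The oxidant should approach C6 anti to the neighbouring C5 ester, giving the trans alcohol, which is also the more stable epimer.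

**Step 6**
Reactants: 9 methyl (1R,6S)-6-hydroxy-4-methyl-5-oxocyclohex-3-ene-1-carboxylate
Product: 10 methyl (1R,6S)-6-[(tert-butyldimethylsilyl)oxy]-4-methyl-5-oxocyclohex-3-ene-1-carboxylate
Conditions: TBSOTf, 2,6-lutidine, CH2Cl2, −78 °C
Reagents that add atoms: tert-butyldimethylsilyl trifluoromethanesulfonate, CC(C)(C)[Si](C)(C)OS(=O)(=O)C(F)(F)F
Why: Silylation of a secondary alcohol with a silyl triflate; the robust silyl group goes on C6 because it has to survive amide bases, methyllithium and the first desilylation.

**Step 7**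
Reactants: 10 methyl (1R,6S)-6-[(tert-butyldimethylsilyl)oxy]-4-methyl-5-oxocyclohex-3-ene-1-carboxylate
Product: 11 methyl (1R,5S,6S)-6-[(tert-butyldimethylsilyl)oxy]-5-hydroxy-4-methylcyclohex-3-ene-1-carboxylate
Conditions: NaBH4, CeCl3·7H2O, MeOH, −78 °C
Reagents that add atoms: none
Why: Luche 1,2-reduction; hydride should add axially to the half-chair with the C5 and C6 substituents equatorial, giving the C1 hydroxyl trans to the C6 silyloxy group and cis to the C5 ester, and the ester is not reduced. This centre is oxidised again in step 15, but a single epimer keeps the key step clean.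

**Step 8**
Reactants: 11 methyl (1R,5S,6S)-6-[(tert-butyldimethylsilyl)oxy]-5-hydroxy-4-methylcyclohex-3-ene-1-carboxylate
Product: 12 methyl (1R,5S,6S)-6-[(tert-butyldimethylsilyl)oxy]-4-methyl-5-[(triethylsilyl)oxy]cyclohex-3-ene-1-carboxylate
Conditions: TESOTf, 2,6-lutidine, CH2Cl2, −78 °C
Reagents that add atoms: triethylsilyl trifluoromethanesulfonate, CC[Si](CC)(CC)OS(=O)(=O)C(F)(F)F
Why: Silylation; the smaller and more labile silyl group is put on C1 so that it can be removed selectively in step 14, and because this oxygen will sit under the lactone bridge in the key step.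

**Step 9**
Reactants: 12 methyl (1R,5S,6S)-6-[(tert-butyldimethylsilyl)oxy]-4-methyl-5-[(triethylsilyl)oxy]cyclohex-3-ene-1-carboxylate
Product: 13 (1R,5S,6S)-6-[(tert-butyldimethylsilyl)oxy]-4-methyl-5-[(triethylsilyl)oxy]cyclohex-3-ene-1-carboxylic acid
Conditions: LiOH, THF/MeOH/H2O, 0 °C → rt; cold dil. HCl to pH 4
Reagents that add atoms: lithium hydroxide, [Li+].[OH-]
Why: Saponification of the methyl ester by acyl–oxygen cleavage; aqueous hydroxide does not enolise the ester appreciably and the trans C5/C6 arrangement is the stable one, so neither epimerisation nor β-elimination of the silyloxy group is expected.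

**Step 10 (key step)**
Reactants: 13 (1R,5S,6S)-6-[(tert-butyldimethylsilyl)oxy]-4-methyl-5-[(triethylsilyl)oxy]cyclohex-3-ene-1-carboxylic acid
Product: 14 (1R,2S,3R,4R,5S)-2-[(tert-butyldimethylsilyl)oxy]-4-iodo-4-methyl-3-[(triethylsilyl)oxy]-6-oxabicyclo[3.2.1]octan-7-one
Conditions: I2, KI, NaHCO3, THF/H2O, 0 °C → rt, dark
Reagents that add atoms: iodine, II
Why: Iodolactonisation; the closest known type is the conversion of cyclohex-3-ene-1-carboxylic acids into 4-iodo-6-oxabicyclo[3.2.1]octan-7-ones. Iodine adds reversibly to both faces of the C2–C3 alkene, but only the iodonium ion on the face opposite the carboxylate can be opened intramolecularly: with the C5 carboxylate axial, its oxygen lies over C3 and attacks anti to iodine. The five-membered lactone closes in a 5-exo mode on the iodonium ion (C3 inside the new ring, C2 outside) and bridges C3 and C5. C3 is set by the tether (oxygen necessarily on the C5 face) and C2 by the anti addition (iodine on the far face, methyl on the C5 face). The step needs attack at C3 and not at C2; the 5-exo diaxial opening and the electron-withdrawing silyloxy group on C1, next to C2, both oppose the Markovnikov pull of the methyl group, and attack at C2 would lead to the same epoxide in step 11 anyway. The trans-vicinal silyloxy groups on C1 and C6 should make the conformer with axial C5 and C6 substituents accessible. Bicarbonate buffering should keep both silyl ethers intact.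

**Step 11**
Reactants: 14 (1R,2S,3R,4R,5S)-2-[(tert-butyldimethylsilyl)oxy]-4-iodo-4-methyl-3-[(triethylsilyl)oxy]-6-oxabicyclo[3.2.1]octan-7-one
Product: 16 (1S,3R,4S,5R,6S)-4-[(tert-butyldimethylsilyl)oxy]-N-methoxy-N,6-dimethyl-5-[(triethylsilyl)oxy]-7-oxabicyclo[4.1.0]heptane-3-carboxamide, via iodohydrin amide 15 (not isolated)
Conditions: AlMe3, MeNH(OMe)·HCl, CH2Cl2, 0 °C → rt; aq. KNaC4H4O6; crude, then K2CO3, MeOH, 0 °C
Reagents that add atoms: N,O-dimethylhydroxylamine hydrochloride, CNOC.Cl
Why: Aminolysis of the lactone by the aluminium amide (Weinreb amide formation) frees the C3 hydroxyl. Carbonate then generates the alkoxide, which is anti to the C2–I bond and displaces iodide with inversion at C2 (epoxide closure of a trans-iodohydrin), so the oxygen stays on the C5 face and the methyl group moves to the other face.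

**Step 12**
Reactants: 16 (1S,3R,4S,5R,6S)-4-[(tert-butyldimethylsilyl)oxy]-N-methoxy-N,6-dimethyl-5-[(triethylsilyl)oxy]-7-oxabicyclo[4.1.0]heptane-3-carboxamide
Product: 17 1-[(1S,3R,4S,5R,6S)-4-[(tert-butyldimethylsilyl)oxy]-6-methyl-5-[(triethylsilyl)oxy]-7-oxabicyclo[4.1.0]heptan-3-yl]ethan-1-one
Conditions: MeLi, THF, −78 °C; aq. NH4Cl
Reagents that add atoms: methyllithium, [Li]C
Why: Ketone synthesis from a Weinreb amide; the chelated tetrahedral adduct stops at single addition, and at −78 °C methyllithium should spare the trisubstituted epoxide.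

**Step 13**
Reactants: 17 1-[(1S,3R,4S,5R,6S)-4-[(tert-butyldimethylsilyl)oxy]-6-methyl-5-[(triethylsilyl)oxy]-7-oxabicyclo[4.1.0]heptan-3-yl]ethan-1-one
Product: 18 1-[(1S,3R,4S,5R,6S)-4-[(tert-butyldimethylsilyl)oxy]-6-methyl-5-[(triethylsilyl)oxy]-7-oxabicyclo[4.1.0]heptan-3-yl]ethenyl trifluoromethanesulfonate
Conditions: KN(SiMe3)2, THF, −78 °C; N-(5-chloropyridin-2-yl)bis(trifluoromethanesulfonimide), −78 → −20 °C
Reagents that add atoms: N-(5-chloropyridin-2-yl)bis(trifluoromethanesulfonimide), FC(F)(F)S(=O)(=O)N(c1ccc(Cl)cn1)S(=O)(=O)C(F)(F)F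
Why: Kinetic enolisation of the methyl ketone on the methyl side followed by O-sulfonylation (enol triflate formation); deprotonation at C5, which would expel the C6 silyloxy group, is slower. The enolate sits on the same face as the epoxide oxygen and so cannot open the epoxide from the rear.

**Step 14**
Reactants: 18 1-[(1S,3R,4S,5R,6S)-4-[(tert-butyldimethylsilyl)oxy]-6-methyl-5-[(triethylsilyl)oxy]-7-oxabicyclo[4.1.0]heptan-3-yl]ethenyl trifluoromethanesulfonate
Product: 19 1-[(1S,3R,4S,5R,6R)-4-[(tert-butyldimethylsilyl)oxy]-5-hydroxy-6-methyl-7-oxabicyclo[4.1.0]heptan-3-yl]ethenyl trifluoromethanesulfonate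
Conditions: HF·pyridine, pyridine, THF, 0 °C
Reagents that add atoms: none
Why: Selective desilylation; buffered HF·pyridine cleaves a triethylsilyl ether much faster than a tert-butyldimethylsilyl ether, and the buffered medium should leave epoxide and enol triflate intact.

**Step 15**
Reactants: 19 1-[(1S,3R,4S,5R,6R)-4-[(tert-butyldimethylsilyl)oxy]-5-hydroxy-6-methyl-7-oxabicyclo[4.1.0]heptan-3-yl]ethenyl trifluoromethanesulfonate
Product: 20 1-[(1S,3R,4S,6S)-4-[(tert-butyldimethylsilyl)oxy]-6-methyl-5-oxo-7-oxabicyclo[4.1.0]heptan-3-yl]ethenyl trifluoromethanesulfonate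
Conditions: DMP, NaHCO3, CH2Cl2, 0 °C → rt
Reagents that add atoms: none
Why: Dess–Martin oxidation of the secondary alcohol under buffered, non-enolising conditions; from here on the epoxide is part of an α,β-epoxy ketone and is less prone to acid-induced opening.

**Step 16**
Reactants: 20 1-[(1S,3R,4S,6S)-4-[(tert-butyldimethylsilyl)oxy]-6-methyl-5-oxo-7-oxabicyclo[4.1.0]heptan-3-yl]ethenyl trifluoromethanesulfonate
Product: 21 1-[(1S,3R,4S,6S)-4-hydroxy-6-methyl-5-oxo-7-oxabicyclo[4.1.0]heptan-3-yl]ethenyl trifluoromethanesulfonate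
Conditions: HF·pyridine, THF, 0 °C → rt
Reagents that add atoms: none
Why: Desilylation with HF·pyridine; an α-silyloxy ketone is cleaved readily, basic fluoride sources are avoided because they can attack enol triflates, and no neighbouring ester is present yet that could migrate.

**Step 17**
Reactants: 21 1-[(1S,3R,4S,6S)-4-hydroxy-6-methyl-5-oxo-7-oxabicyclo[4.1.0]heptan-3-yl]ethenyl trifluoromethanesulfonate; 22 3-methylbutanoyl chloride
Product: 23 (1S,3S,4R,6S)-1-methyl-2-oxo-4-{1-[(trifluoromethanesulfonyl)oxy]ethenyl}-7-oxabicyclo[4.1.0]heptan-3-yl 3-methylbutanoate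
Conditions: 22, pyridine, DMAP (cat.), CH2Cl2, 0 °C
Reagents that add atoms: none
Why: Acylation of the alcohol with an acid chloride under nucleophilic catalysis; pyridine is too weak a base to epimerise C6 at a useful rate, and the trans C5/C6 arrangement is the stable one in any case.

**Step 18**
Reactants: 24 2-methylbut-3-yn-2-ol
Product: 25 3-hydroperoxy-3-methylbut-1-yne
Conditions: 50% aq. H2O2, H2SO4, 0 °C
Reagents that add atoms: hydrogen peroxide, OO
Why: SN1 perhydrolysis of a tertiary propargylic alcohol; acid ionises the alcohol and concentrated hydrogen peroxide captures the cation.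

**Step 19**
Reactants: 25 3-hydroperoxy-3-methylbut-1-yne
Product: 26 3-[(2-methoxypropan-2-yl)peroxy]-3-methylbut-1-yne
Conditions: 2-methoxypropene, PPTS (cat.), CH2Cl2, 0 °C
Reagents that add atoms: 2-methoxypropene, COC(C)=C
Why: Acid-catalysed addition of the hydroperoxide to an enol ether (perketal formation) masks the O–H for the palladium steps.

**Step 20**
Reactants: 26 3-[(2-methoxypropan-2-yl)peroxy]-3-methylbut-1-yne
Product: 27 tributyl{(1E)-3-[(2-methoxypropan-2-yl)peroxy]-3-methylbut-1-en-1-yl}stannane
Conditions: Bu3SnH, PdCl2(PPh3)2 (cat.), THF, 0 °C → rt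
Reagents that add atoms: tributyltin hydride, CCCC[SnH](CCCC)CCCC
Why: Palladium-catalysed syn-hydrostannation of a terminal alkyne; the quaternary propargylic carbon steers tin to the terminal carbon and gives the (E)-alkenylstannane. Radical conditions are avoided because stannyl radicals attack O–O bonds.

**Step 21**
Reactants: 23 (1S,3S,4R,6S)-1-methyl-2-oxo-4-{1-[(trifluoromethanesulfonyl)oxy]ethenyl}-7-oxabicyclo[4.1.0]heptan-3-yl 3-methylbutanoate; 27 tributyl{(1E)-3-[(2-methoxypropan-2-yl)peroxy]-3-methylbut-1-en-1-yl}stannane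
Product: 28 (1S,3S,4S,6S)-4-{(4E)-6-[(2-methoxypropan-2-yl)peroxy]-6-methyl-3-oxohepta-1,4-dien-2-yl}-1-methyl-2-oxo-7-oxabicyclo[4.1.0]heptan-3-yl 3-methylbutanoate
Conditions: Pd(PPh3)4 (cat.), LiCl, CO (3 atm), THF, 55 °C
Reagents that add atoms: carbon monoxide, [C-]#[O+]
Why: Carbonylative Stille coupling; oxidative addition of the enol triflate to zerovalent palladium (chloride from LiCl stabilises the alkenylpalladium species), CO insertion to the acyl complex, transmetalation with retention of alkene geometry and reductive elimination give the divinyl ketone. CO pressure suppresses direct coupling, and the perketal is a dialkyl-type peroxide, which is expected to tolerate the catalyst.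

**Step 22**
Reactants: 28 (1S,3S,4S,6S)-4-{(4E)-6-[(2-methoxypropan-2-yl)peroxy]-6-methyl-3-oxohepta-1,4-dien-2-yl}-1-methyl-2-oxo-7-oxabicyclo[4.1.0]heptan-3-yl 3-methylbutanoate
Product: 29 (1S,3S,4S,6S)-4-[(4E)-6-hydroperoxy-6-methyl-3-oxohepta-1,4-dien-2-yl]-1-methyl-2-oxo-7-oxabicyclo[4.1.0]heptan-3-yl 3-methylbutanoate
Conditions: AcOH/THF/H2O, rt
Reagents that add atoms: none
Why: Mild acid hydrolysis of the perketal (acetal cleavage) frees the hydroperoxide; dilute acetic acid should leave the epoxy ketone, the ester and the dienone untouched.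

## Compound list

1 | (R)-4-benzyl-1,3-oxazolidin-2-one | O=C1N[C@H](Cc2ccccc2)CO1 | starting material
2 | acryloyl chloride | C=CC(=O)Cl | starting material
3 | (R)-3-acryloyl-4-benzyl-1,3-oxazolidin-2-one | C=CC(=O)N1[C@H](Cc2ccccc2)COC1=O | intermediate
4 | isoprene | C=CC(C)=C | starting material
5 | (R)-4-benzyl-3-[(S)-4-methylcyclohex-3-ene-1-carbonyl]-1,3-oxazolidin-2-one | O=C([C@@H]1CC=C(C)CC1)N1[C@H](Cc2ccccc2)COC1=O | intermediate
6 | methyl (S)-4-methylcyclohex-3-ene-1-carboxylate | COC(=O)[C@@H]1CC=C(C)CC1 | intermediate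
7 | methyl (1R,5RS)-5-hydroxy-4-methylcyclohex-3-ene-1-carboxylate (both carbinol epimers) | COC(=O)[C@@H]1CC=C(C)C(O)C1 | intermediate (not isolated)
8 | methyl (R)-4-methyl-5-oxocyclohex-3-ene-1-carboxylate | COC(=O)[C@@H]1CC=C(C)C(=O)C1 | intermediate
9 | methyl (1R,6S)-6-hydroxy-4-methyl-5-oxocyclohex-3-ene-1-carboxylate | COC(=O)[C@@H]1CC=C(C)C(=O)[C@H]1O | intermediate
10 | methyl (1R,6S)-6-[(tert-butyldimethylsilyl)oxy]-4-methyl-5-oxocyclohex-3-ene-1-carboxylate | COC(=O)[C@@H]1CC=C(C)C(=O)[C@H]1O[Si](C)(C)C(C)(C)C | intermediate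
11 | methyl (1R,5S,6S)-6-[(tert-butyldimethylsilyl)oxy]-5-hydroxy-4-methylcyclohex-3-ene-1-carboxylate | COC(=O)[C@@H]1CC=C(C)[C@H](O)[C@H]1O[Si](C)(C)C(C)(C)C | intermediate
12 | methyl (1R,5S,6S)-6-[(tert-butyldimethylsilyl)oxy]-4-methyl-5-[(triethylsilyl)oxy]cyclohex-3-ene-1-carboxylate | COC(=O)[C@@H]1CC=C(C)[C@H](O[Si](CC)(CC)CC)[C@H]1O[Si](C)(C)C(C)(C)C | intermediate
13 | (1R,5S,6S)-6-[(tert-butyldimethylsilyl)oxy]-4-methyl-5-[(triethylsilyl)oxy]cyclohex-3-ene-1-carboxylic acid (key-step precursor) | OC(=O)[C@@H]1CC=C(C)[C@H](O[Si](CC)(CC)CC)[C@H]1O[Si](C)(C)C(C)(C)C | intermediate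
14 | (1R,2S,3R,4R,5S)-2-[(tert-butyldimethylsilyl)oxy]-4-iodo-4-methyl-3-[(triethylsilyl)oxy]-6-oxabicyclo[3.2.1]octan-7-one (key-step product) | O=C3[C@@H]1C[C@H](O3)[C@@](C)(I)[C@H](O[Si](CC)(CC)CC)[C@H]1O[Si](C)(C)C(C)(C)C | intermediate
15 | (1R,2S,3R,4R,5S)-2-[(tert-butyldimethylsilyl)oxy]-5-hydroxy-4-iodo-N-methoxy-N,4-dimethyl-3-[(triethylsilyl)oxy]cyclohexane-1-carboxamide | CON(C)C(=O)[C@@H]1C[C@H](O)[C@@](C)(I)[C@H](O[Si](CC)(CC)CC)[C@H]1O[Si](C)(C)C(C)(C)C | intermediate (not isolated)
16 | (1S,3R,4S,5R,6S)-4-[(tert-butyldimethylsilyl)oxy]-N-methoxy-N,6-dimethyl-5-[(triethylsilyl)oxy]-7-oxabicyclo[4.1.0]heptane-3-carboxamide | CON(C)C(=O)[C@@H]1C[C@@H]2O[C@]2(C)[C@H](O[Si](CC)(CC)CC)[C@H]1O[Si](C)(C)C(C)(C)C | intermediate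
17 | 1-[(1S,3R,4S,5R,6S)-4-[(tert-butyldimethylsilyl)oxy]-6-methyl-5-[(triethylsilyl)oxy]-7-oxabicyclo[4.1.0]heptan-3-yl]ethan-1-one | CC(=O)[C@@H]1C[C@@H]2O[C@]2(C)[C@H](O[Si](CC)(CC)CC)[C@H]1O[Si](C)(C)C(C)(C)C | intermediate
18 | 1-[(1S,3R,4S,5R,6S)-4-[(tert-butyldimethylsilyl)oxy]-6-methyl-5-[(triethylsilyl)oxy]-7-oxabicyclo[4.1.0]heptan-3-yl]ethenyl trifluoromethanesulfonate | C=C(OS(=O)(=O)C(F)(F)F)[C@@H]1C[C@@H]2O[C@]2(C)[C@H](O[Si](CC)(CC)CC)[C@H]1O[Si](C)(C)C(C)(C)C | intermediate
19 | 1-[(1S,3R,4S,5R,6R)-4-[(tert-butyldimethylsilyl)oxy]-5-hydroxy-6-methyl-7-oxabicyclo[4.1.0]heptan-3-yl]ethenyl trifluoromethanesulfonate | C=C(OS(=O)(=O)C(F)(F)F)[C@@H]1C[C@@H]2O[C@]2(C)[C@H](O)[C@H]1O[Si](C)(C)C(C)(C)C | intermediate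
20 | 1-[(1S,3R,4S,6S)-4-[(tert-butyldimethylsilyl)oxy]-6-methyl-5-oxo-7-oxabicyclo[4.1.0]heptan-3-yl]ethenyl trifluoromethanesulfonate | C=C(OS(=O)(=O)C(F)(F)F)[C@@H]1C[C@@H]2O[C@]2(C)C(=O)[C@H]1O[Si](C)(C)C(C)(C)C | intermediate
21 | 1-[(1S,3R,4S,6S)-4-hydroxy-6-methyl-5-oxo-7-oxabicyclo[4.1.0]heptan-3-yl]ethenyl trifluoromethanesulfonate | C=C(OS(=O)(=O)C(F)(F)F)[C@@H]1C[C@@H]2O[C@]2(C)C(=O)[C@H]1O | intermediate
22 | 3-methylbutanoyl chloride | CC(C)CC(=O)Cl | starting material
23 | (1S,3S,4R,6S)-1-methyl-2-oxo-4-{1-[(trifluoromethanesulfonyl)oxy]ethenyl}-7-oxabicyclo[4.1.0]heptan-3-yl 3-methylbutanoate | C=C(OS(=O)(=O)C(F)(F)F)[C@@H]1C[C@@H]2O[C@]2(C)C(=O)[C@H]1OC(=O)CC(C)C | intermediate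
24 | 2-methylbut-3-yn-2-ol | C#CC(C)(C)O | starting material
25 | 3-hydroperoxy-3-methylbut-1-yne | C#CC(C)(C)OO | intermediate
26 | 3-[(2-methoxypropan-2-yl)peroxy]-3-methylbut-1-yne | C#CC(C)(C)OOC(C)(C)OC | intermediate
27 | tributyl{(1E)-3-[(2-methoxypropan-2-yl)peroxy]-3-methylbut-1-en-1-yl}stannane | CCCC[Sn](CCCC)(CCCC)/C=C/C(C)(C)OOC(C)(C)OC | intermediate
28 | (1S,3S,4S,6S)-4-{(4E)-6-[(2-methoxypropan-2-yl)peroxy]-6-methyl-3-oxohepta-1,4-dien-2-yl}-1-methyl-2-oxo-7-oxabicyclo[4.1.0]heptan-3-yl 3-methylbutanoate | C=C(C(=O)/C=C/C(C)(C)OOC(C)(C)OC)[C@@H]1C[C@@H]2O[C@]2(C)C(=O)[C@H]1OC(=O)CC(C)C | intermediate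
29 | (1S,3S,4S,6S)-4-[(4E)-6-hydroperoxy-6-methyl-3-oxohepta-1,4-dien-2-yl]-1-methyl-2-oxo-7-oxabicyclo[4.1.0]heptan-3-yl 3-methylbutanoate | C=C(C(=O)/C=C/C(C)(C)OO)[C@@H]1C[C@@H]2O[C@]2(C)C(=O)[C@H]1OC(=O)CC(C)C | target

## Step count and least certain steps

Total: 22 steps. Longest linear sequence: 19 steps (steps 1–17, 21 and 22); the stannane branch (steps 18–20) joins at step 21.

**Step 10 (key step).** The reactive conformer places the C1 silyloxy group on the same face as the incoming carboxylate, and in the product it lies under the lactone bridge. This may slow the ring closure enough for intermolecular capture of the iodonium ion by water, or for loss of the triethylsilyl group on long exposure. Leakage to attack at C2 would be harmless, since both lactones give the same epoxide.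
Fallback (hydroxyl-directed epoxidation instead of the tether): set out from 11, whose C1 hydroxyl lies on the C5 face. Epoxidation with t-BuOOH and catalytic VO(acac)2 should deliver oxygen syn to that hydroxyl and give methyl (1S,3R,4S,5R,6R)-4-[(tert-butyldimethylsilyl)oxy]-5-hydroxy-6-methyl-7-oxabicyclo[4.1.0]heptane-3-carboxylate F1. Silylation (TESOTf, 2,6-lutidine) gives methyl (1S,3R,4S,5R,6S)-4-[(tert-butyldimethylsilyl)oxy]-6-methyl-5-[(triethylsilyl)oxy]-7-oxabicyclo[4.1.0]heptane-3-carboxylate F2. Aminolysis of the ester with MeNH(OMe)·HCl and i-PrMgCl at −20 °C rejoins the route at 16. Facial control then depends on the C1 centre from step 7 instead of on C5.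

**Step 4.** The ene oxidation may attack the C2 methyl group instead of the ring methylene, or stall on an alkene that carries a remote electron-withdrawing ester; over-oxidation is also possible.
Fallback (oxidation at the alkene carbon with transposition, run in the enantiomeric series): because the transposed enone of one adduct is the non-transposed enone of its mirror image, the sequence sets out from 4 and 2 with the other auxiliary. (S)-3-Acryloyl-4-benzyl-1,3-oxazolidin-2-one F3 (made as in step 1 from (S)-4-benzyl-1,3-oxazolidin-2-one) gives, as in steps 2 and 3, (S)-4-benzyl-3-[(R)-4-methylcyclohex-3-ene-1-carbonyl]-1,3-oxazolidin-2-one F4 and methyl (R)-4-methylcyclohex-3-ene-1-carboxylate F5. Nitrosyl chloride (isoamyl nitrite, HCl) adds with nitrogen on the alkene CH and chloride on the methyl-bearing carbon to give, after tautomerisation, methyl (1R)-4-chloro-3-(hydroxyimino)-4-methylcyclohexane-1-carboxylate F6. Pyridine removes HCl into conjugation to give methyl (1R)-5-(hydroxyimino)-4-methylcyclohex-3-ene-1-carboxylate F7, and hydrolysis with aqueous oxalic acid gives 8.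

**Step 11.** The Lewis-acidic aluminium amide may ionise or eliminate the tertiary iodide before the hindered lactone carbonyl is attacked, and the freed hydroxy amide may relactonise in competition with epoxide closure.
Fallback (hydroxide opening, then amide coupling): set out from 14. LiOH in aqueous THF opens the lactone and the alkoxide closes the epoxide in the same pot, giving (1S,3R,4S,5R,6S)-4-[(tert-butyldimethylsilyl)oxy]-6-methyl-5-[(triethylsilyl)oxy]-7-oxabicyclo[4.1.0]heptane-3-carboxylic acid F8. The carboxyl group is on the same face as the epoxide oxygen and cannot reopen it. Coupling with MeNH(OMe)·HCl (carbodiimide, HOBt, i-Pr2NEt) returns to the route at 16.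

**Step 21.** Direct coupling without CO insertion may compete. Slow oxidative addition of the hindered triflate could leave the substrate at 55 °C long enough for palladium-mediated isomerisation of the epoxy ketone or reduction of the O–O bond by phosphine. The product dienone may also oligomerise.
Fallback (separate carbonylation and C–C coupling): set out from 23. Hydroxycarbonylation (Pd(OAc)2, PPh3, CO at 1 atm, KOAc, DMF, rt) gives 2-[(1S,3S,4S,6S)-6-methyl-4-[(3-methylbutanoyl)oxy]-5-oxo-7-oxabicyclo[4.1.0]heptan-3-yl]prop-2-enoic acid F9. 1-Chloro-N,N,2-trimethylprop-1-en-1-amine converts it under neutral conditions into 2-[(1S,3S,4S,6S)-6-methyl-4-[(3-methylbutanoyl)oxy]-5-oxo-7-oxabicyclo[4.1.0]heptan-3-yl]prop-2-enoyl chloride F10. Stille acylation of F10 with 27 (Pd2(dba)3 cat., THF, rt) gives 28 without CO pressure or heating.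

## Further compounds

F1 | step 10 | methyl (1S,3R,4S,5R,6R)-4-[(tert-butyldimethylsilyl)oxy]-5-hydroxy-6-methyl-7-oxabicyclo[4.1.0]heptane-3-carboxylate | COC(=O)[C@@H]1C[C@@H]2O[C@]2(C)[C@H](O)[C@H]1O[Si](C)(C)C(C)(C)C
F2 | step 10 | methyl (1S,3R,4S,5R,6S)-4-[(tert-butyldimethylsilyl)oxy]-6-methyl-5-[(triethylsilyl)oxy]-7-oxabicyclo[4.1.0]heptane-3-carboxylate | COC(=O)[C@@H]1C[C@@H]2O[C@]2(C)[C@H](O[Si](CC)(CC)CC)[C@H]1O[Si](C)(C)C(C)(C)C
F3 | step 4 | (S)-3-acryloyl-4-benzyl-1,3-oxazolidin-2-one | C=CC(=O)N1[C@@H](Cc2ccccc2)COC1=O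
F4 | step 4 | (S)-4-benzyl-3-[(R)-4-methylcyclohex-3-ene-1-carbonyl]-1,3-oxazolidin-2-one | O=C([C@H]1CC=C(C)CC1)N1[C@@H](Cc2ccccc2)COC1=O
F5 | step 4 | methyl (R)-4-methylcyclohex-3-ene-1-carboxylate | COC(=O)[C@H]1CC=C(C)CC1
F6 | step 4 | methyl (1R)-4-chloro-3-(hydroxyimino)-4-methylcyclohexane-1-carboxylate (mixture at C4) | COC(=O)[C@H]1CC(=NO)C(C)(Cl)CC1
F7 | step 4 | methyl (1R)-5-(hydroxyimino)-4-methylcyclohex-3-ene-1-carboxylate | COC(=O)[C@H]1CC(=NO)C(C)=CC1
F8 | step 11 | (1S,3R,4S,5R,6S)-4-[(tert-butyldimethylsilyl)oxy]-6-methyl-5-[(triethylsilyl)oxy]-7-oxabicyclo[4.1.0]heptane-3-carboxylic acid | OC(=O)[C@@H]1C[C@@H]2O[C@]2(C)[C@H](O[Si](CC)(CC)CC)[C@H]1O[Si](C)(C)C(C)(C)C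
F9 | step 21 | 2-[(1S,3S,4S,6S)-6-methyl-4-[(3-methylbutanoyl)oxy]-5-oxo-7-oxabicyclo[4.1.0]heptan-3-yl]prop-2-enoic acid | C=C(C(=O)O)[C@@H]1C[C@@H]2O[C@]2(C)C(=O)[C@H]1OC(=O)CC(C)C
F10 | step 21 | 2-[(1S,3S,4S,6S)-6-methyl-4-[(3-methylbutanoyl)oxy]-5-oxo-7-oxabicyclo[4.1.0]heptan-3-yl]prop-2-enoyl chloride | C=C(C(=O)Cl)[C@@H]1C[C@@H]2O[C@]2(C)C(=O)[C@H]1OC(=O)CC(C)C
A1 | alternative 1 | 3-[(1R,6R)-4-methyl-6-(3-methylbutanoyloxy)cyclohex-3-ene-1-carbonyl]-1,3-oxazolidin-2-one | O=C1OCCN1C(=O)[C@@H]2CC=C(C)C[C@H]2OC(=O)CC(C)C
A2 | alternative 1 | 3-[(2E)-3-(3-methylbutanoyloxy)prop-2-enoyl]-1,3-oxazolidin-2-one | O=C1OCCN1C(=O)/C=C/OC(=O)CC(C)C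
A3 | alternative 2 | (1S,3S,4S,6S)-4-{(4E)-6-[(2-methoxypropan-2-yl)peroxy]-6-methyl-3-oxohepta-1,4-dien-2-yl}-1-methyl-2-oxo-7-oxabicyclo[4.1.0]heptan-3-yl 3-methylbutanoate | C=C(C(=O)/C=C/C(C)(C)OOC(C)(C)OC)[C@@H]1C[C@@H]2O[C@]2(C)C(=O)[C@H]1OC(=O)CC(C)C
A4 | alternative 3 | (2S,3R,5R)-2-hydroxy-2-methyl-5-(prop-1-en-2-yl)-3-[(triethylsilyl)oxy]cyclohexan-1-one | C=C(C)[C@@H]1C[C@@H](O[Si](CC)(CC)CC)[C@](C)(O)C(=O)C1
A5 | alternative 3 | (3R,5R)-6-oxo-3-(prop-1-en-2-yl)-5-[(triethylsilyl)oxy]heptanal | C=C(C)[C@@H](CC=O)C[C@@H](O[Si](CC)(CC)CC)C(C)=O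
A6 | alternative 3 | (R)-limonene | CC1=CC[C@@H](CC1)C(C)=C
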